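## Analysis of the target

Heteroartonin A (25) is a flavone. Ring A (C4a–C8a) carries hydroxyls at C5 and C7, ring C (O1, C2, C3, C4) carries a prenyl group at C3, and ring B (C1′–C6′) is attached at C2. Ring B has only one hydrogen, at C6′; it bears a hydroxyl at C2′, a prenyl group at C3′, a methoxy group at C4′ and a hydroxyl at C5′. The molecule has no stereocentre, so any stereochemical element of a route (an olefin geometry, the C2/C3 centres of a flavanone) is transient and is erased at the flavone stage.

The sensitive groups are:
- the two trisubstituted alkenes, which cyclise onto the neighbouring 2′-hydroxyl under protic or Lewis acids and exclude electrophilic halogen, peracids and hydrogenation once they are in place;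
- the hydroquinone-type ring B, which is oxidised to a quinone when its phenols are free;
- the four phenols, which must be masked against bases and arynes.

The difficulty lies in three places. The C2–C1′ junction is crowded, flanked by the C3 prenyl group and the C2′ oxygen. The C3 prenyl group must be introduced as a C-alkylation only. Acylation of a phloroglucinol-type ring A normally needs Friedel–Crafts or Fries conditions that neither prenyl groups nor acetal protecting groups tolerate.

The strategy rests on one feature of ring A. O1 sits on C8a and the C4 carbonyl on the neighbouring C4a, with the C5 oxygen directly beside C4a. An aryne spanning C4a and C8a, polarised by the C5 alkoxy group, can deliver this 1,2-relationship by inserting into a carboxyl C–O bond.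

## Retrosynthetic reasoning

**25 to 24.** The four phenols are uncovered last, by cutting the four O–CH2 acetal bonds. Methoxymethyl ethers are used on all four oxygens because they survive organolithium bases, hot fluoride, enolisation and a quinone oxidant. They come off with dilute acid near room temperature, which is the only acid exposure of the two prenyl groups.

**24 to 22 (through 23).** The C2=C3 double bond is taken back to the saturated ketone 22. This oxidation-level adjustment is accepted because an acid partner at the alkyne level could not carry the C3 prenyl group. The forward reaction must remove a hydride from C2 and the substituent on the C4 oxygen without touching the allylic and benzylic CH2 groups. Turning the ketone into silyl enol ether 23 makes C2–H by far the best hydride donor in the molecule.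

**22 to 21.** The O1–C2 bond is cut, which opens ring C to the 2′-hydroxychalcone 21. The forward reaction is a reversible conjugate addition of the phenol oxygen to the enone. Its stereochemical outcome does not matter because both new centres disappear in the next step.

**21 to 19 and 8 (through 20).** Both bonds that tie ring A to the rest are cut together: O1–C8a and C4–C4a. They sit on adjacent ring carbons, so ring A can arrive as aryne 20, released from silyl triflate 8, and the remainder as carboxylic acid 19. This is the most convergent cut available: ring B, C2, C3, C4 and both prenyl groups come in one piece, and ring A is attached without any Lewis-acid acylation. The forward reaction must: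
- place the oxygen on C8a and not on C4a;
- move the acyl group onto C4a faster than the aryl anion is protonated;
- leave the prenyl groups alone.

**19 to 18, then to 15 and 17.** The acid comes from ester 18, and the olefin that becomes C2=C3 is cut to aldehyde 15 and phosphonate 17. The C3 prenyl group travels in the phosphonate, made from 16 and 13 by alkylation of a carbon stabilised by phosphorus and the ester. That prenylation can only occur at carbon. The olefin geometry has no consequence later.

**15 to 12 and 13; 12 to 11, 10 and 9.** The C3′–CH2 bond is cut. C3′ lies between the C2′ methoxymethoxy and the C4′ methoxy group, the position of ring B most readily lithiated. The formyl carbon is installed first: bromination of 10 para to the methoxy group gives 11, and exchange plus formylation gives 12. The order matters because para direction by the methoxy group is reliable only while one of its ortho positions is still free and the group can lie in the ring plane. During the lithiation the aldehyde is masked in the flask as amino alkoxide 14. All three ring B oxygens come from 9.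

**8 to 6, 3, 2 and 1.** The O–S bond and the C–Si bond are cut. The silyl group is placed ortho to a carbamate in 3, which acts as directing group and as masked phenol (6, then 7). Phenol 2 comes from 1 by twofold etherification.

## Alternatives that were turned down

**Alternative 1: Danheiser benzannulation for ring B.**
- Disconnection: ring B is divided into a four-carbon vinylketene unit (C1′, C6′, C5′ and the ketene carbon C2′) and a two-carbon alkyne (C3′, C4′).
- Forward key step: Wolff rearrangement of diazo enone A2 gives a chromonyl vinylketene. It adds methoxyalkyne A3 by [2+2] cycloaddition; the cyclobutenone opens (4π) and recloses (6π) to phenol A1.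
- For: four ring bonds form in one operation. The alkyne polarity dictates the 2′-OH/3′-prenyl/4′-OMe pattern, so ring B regiochemistry is not in question. On this point it is stronger than the chosen route, which depends on a site-selective lithiation in step 8.
- Against: A1 has hydrogen at C5′. That carbon derives from the diazo carbon, which cannot carry oxygen, so a late para-hydroxylation of the 2′-phenol would be needed on an electron-rich ring next to two prenyl groups. A2 also presupposes a finished 3-prenylchromone with a vinyl ketone side chain at C2, hence a long linear sequence before the key step. The chromone chromophore competes in the photolysis, and ynol ether A3 is labile.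
- Comparison: the chosen strategy offers all three ring B oxygens from 9, no late oxidation of ring B, and a convergent union of two fragments of similar size.

**Alternative 2: umpolung hydroacylation closing ring C.**
- Disconnection: C3–C4.
- Forward key step: an N-heterocyclic carbene converts the aldehyde of dienyl ether A5 into an acyl anion equivalent. It adds to the near diene carbon, with hydrogen delivered to the next carbon, giving flavanone A4, the same compound as 22.
- For: the ring A building block is a simple protected salicylaldehyde, far easier to make than 8; on this point the alternative is stronger. The step is catalytic and needs neither an aryne nor a sealed tube.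
- Against: A5 is an aryl ether of a carbinol that is both benzylic to an electron-rich ring and dienylic. Ionisation, allylic transposition and aromatic Claisen shift onto C8 threaten it during its preparation and during heating with base. The aldehyde is flanked by two oxygen substituents and forms the carbene adduct slowly. Hydroacylation of an internal, unactivated diene must be 1,2-selective. After the key step the route needs the same dehydrogenation and deprotection, so nothing is saved later.
- Comparison: the chosen strategy pays with a harder ring A fragment. In return it joins two robust partners, and the O1–C2 bond is formed last under equilibrating conditions.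

**Alternative 3: silyloxyfuran cycloaddition for ring B.**
- Disconnection: ring B is cut into furan A7 (C2′–C5′) and the alkyne of ethynylchromone A8 (C1′, C6′).
- Forward key step: [4+2] cycloaddition, opening of the oxygen bridge at the silyloxy-bearing bridgehead, and aromatisation to A6.
- For: A6 is already at the flavone oxidation level with every ring B substituent in place. The endgame is only removal of silyl and methoxymethyl groups, shorter than the chosen endgame by two steps. Ring B regiochemistry is secured by the polarity of both partners.
- Against: the alkyne of A8 is activated only vinylogously through C2=C3–C4=O and is shielded by the C3 prenyl group. Silyloxyfurans combine cleanly only with strongly electron-poor dienophiles and otherwise give open-chain conjugate adducts or revert. A7 is hydrolytically labile. A8 again requires a complete 3-prenylchromone before the key step.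
- Comparison: the chosen strategy offers a bond-forming event of a type documented for unsaturated acids and two storable precursors. The price is the flavanone detour.

Key step: step 12

Remark: flavone numbering (O1, C2–C8a, C1′–C6′) is used for all intermediates, also before the rings exist; 22 and 23 are racemates whose stereocentres are removed in step 14.

## Route

Step 1
Reactants: 1 phloroglucinol
Product: 2 3,5-bis(methoxymethoxy)phenol
Conditions: MOMCl (2.0 equiv), i-Pr2NEt, THF/DMF, 0 °C → rt
Reagents that add atoms: chloromethyl methyl ether, COCCl
Why: O-alkylation of the phenoxide with the chloromethyl ether (Williamson type); with two equivalents the bis-ether should be the main component of a statistical mixture, and mono- and tris-ether can be separated by chromatography.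

Step 2
Reactants: 2 3,5-bis(methoxymethoxy)phenol
Product: 3 3,5-bis(methoxymethoxy)phenyl N-isopropylcarbamate
Conditions: i-PrNCO, Et3N (cat.), CH2Cl2, rt
Reagents that add atoms: isopropyl isocyanate, CC(C)N=C=O
Why: Base-catalysed addition of the phenol to the isocyanate (carbamoylation); the N-monoalkyl carbamate is chosen because it can later be removed under mild base.

Step 3
Reactants: 3 3,5-bis(methoxymethoxy)phenyl N-isopropylcarbamate
Product: 6 3,5-bis(methoxymethoxy)-2-(trimethylsilyl)phenyl N-isopropylcarbamate, via N-silyl carbamate 4 (not isolated), via disilyl carbamate 5 (not isolated)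
Conditions: TBSOTf, TMEDA, Et2O, 0 °C → rt; n-BuLi (2.2 equiv), TMEDA, −78 °C; TMSCl, −78 °C → rt; aq NH4Cl
Reagents that add atoms: chlorotrimethylsilane, C[Si](C)(C)Cl
Why: Directed ortho-metalation of the carbamate after in situ N-silylation; the carbamate outranks the methoxymethoxy groups, so lithiation should occur at C2, flanked by carbamate and one acetal oxygen, rather than at C4 between the two acetals. The N–Si bond is hydrolysed on work-up.

Step 4
Reactants: 6 3,5-bis(methoxymethoxy)-2-(trimethylsilyl)phenyl N-isopropylcarbamate
Product: 8 3,5-bis(methoxymethoxy)-2-(trimethylsilyl)phenyl trifluoromethanesulfonate, via silyl phenol 7 (not isolated)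
Conditions: DBU, Et2NH, MeCN, 40 °C; then PhNTf2, rt
Reagents that add atoms: N-phenylbis(trifluoromethanesulfonimide), O=S(=O)(N(c1ccccc1)S(=O)(=O)C(F)(F)F)C(F)(F)F
Why: E1cB cleavage of the N–H carbamate by DBU (the isocyanate is scavenged by Et2NH) frees the phenoxide, which is sulfonylated in the same flask by the mild triflating agent; neither stage is acidic, so the acetals and the aryl–silicon bond should survive.

Step 5
Reactants: 9 methoxyhydroquinone
Product: 10 2-methoxy-1,4-bis(methoxymethoxy)benzene
Conditions: MOMCl (2.5 equiv), i-Pr2NEt, CH2Cl2, 0 °C → rt, under argon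
Reagents that add atoms: chloromethyl methyl ether, COCCl
Why: Twofold O-alkylation (Williamson type); exclusion of air keeps the hydroquinone from being oxidised before both oxygens are capped.

Step 6
Reactants: 10 2-methoxy-1,4-bis(methoxymethoxy)benzene
Product: 11 1-bromo-4-methoxy-2,5-bis(methoxymethoxy)benzene
Conditions: NBS (1.0 equiv), MeCN, 0 °C, dark
Reagents that add atoms: N-bromosuccinimide, O=C1CCC(=O)N1Br
Why: Electrophilic aromatic bromination; as in other 1,2,4-trialkoxybenzenes the position para to the methoxy group and ortho to an acetal oxygen (the future C1′) should react. It is done before C3′ is substituted, while the methoxy group can still conjugate with the ring.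

Step 7
Reactants: 11 1-bromo-4-methoxy-2,5-bis(methoxymethoxy)benzene
Product: 12 4-methoxy-2,5-bis(methoxymethoxy)benzaldehyde
Conditions: n-BuLi, THF, −78 °C; DMF, −78 °C → rt; H2O
Reagents that add atoms: N,N-dimethylformamide, CN(C)C=O
Why: Bromine–lithium exchange is faster than any deprotonation at −78 °C, and the aryllithium is formylated by DMF (Bouveault-type formylation).

Step 8
Reactants: 12 4-methoxy-2,5-bis(methoxymethoxy)benzaldehyde; 13 prenyl bromide
Product: 15 4-methoxy-2,5-bis(methoxymethoxy)-3-(3-methylbut-2-en-1-yl)benzaldehyde, via lithium amino alkoxide 14 (not isolated)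
Conditions: N-methylpiperazine, n-BuLi, THF, −20 °C; 12; then n-BuLi, −20 °C; CuBr·SMe2, −78 °C; 13, −78 → 0 °C; H2O
Reagents that add atoms: none
Why: The lithium amide adds to the aldehyde and masks it as an α-amino alkoxide, a weak directing group, so directed ortho-metalation should take place at C3′, flanked by the acetal oxygen and the methoxy group. Transmetalation to copper and SN2 substitution of the allylic bromide installs the prenyl group, and aqueous work-up returns the aldehyde.

Step 9
Reactants: 16 triethyl phosphonoacetate; 13 prenyl bromide
Product: 17 ethyl 2-(diethoxyphosphoryl)-5-methylhex-4-enoate (racemic)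
Conditions: NaH, THF/DMF, 0 °C → rt (16 in excess)
Reagents that add atoms: none
Why: C-alkylation of the phosphonate-stabilised carbanion with the primary allylic bromide; an excess of 16 suppresses double alkylation.

Step 10
Reactants: 15 4-methoxy-2,5-bis(methoxymethoxy)-3-(3-methylbut-2-en-1-yl)benzaldehyde; 17 ethyl 2-(diethoxyphosphoryl)-5-methylhex-4-enoate
Product: 18 ethyl (2E)-3-[4-methoxy-2,5-bis(methoxymethoxy)-3-(3-methylbut-2-en-1-yl)phenyl]-2-(3-methylbut-2-en-1-yl)prop-2-enoate
Conditions: NaH, THF, 0 → 60 °C
Reagents that add atoms: none
Why: Horner–Wadsworth–Emmons olefination; with an aromatic aldehyde and a sodium phosphonate the E isomer (aryl trans to the ester) should predominate. A minor Z isomer can be removed, and would in any case lead to the same flavanone.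

Step 11
Reactants: 18 ethyl (2E)-3-[4-methoxy-2,5-bis(methoxymethoxy)-3-(3-methylbut-2-en-1-yl)phenyl]-2-(3-methylbut-2-en-1-yl)prop-2-enoate
Product: 19 (2E)-3-[4-methoxy-2,5-bis(methoxymethoxy)-3-(3-methylbut-2-en-1-yl)phenyl]-2-(3-methylbut-2-en-1-yl)prop-2-enoic acid
Conditions: LiOH·H2O, THF/MeOH/H2O, 60 °C; then 1 M HCl to pH 4, 0 °C
Reagents that add atoms: lithium hydroxide, [Li+].[OH-]
Why: Saponification of the hindered acrylate; the carboxylate formed protects the allylic positions from deprotonation, and brief cold acidification to pH 4 should leave the aryl acetals intact.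

Step 12
Reactants: 19 (2E)-3-[4-methoxy-2,5-bis(methoxymethoxy)-3-(3-methylbut-2-en-1-yl)phenyl]-2-(3-methylbut-2-en-1-yl)prop-2-enoic acid; 8 3,5-bis(methoxymethoxy)-2-(trimethylsilyl)phenyl trifluoromethanesulfonate
Product: 21 (2E)-1-[2-hydroxy-4,6-bis(methoxymethoxy)phenyl]-3-[4-methoxy-2,5-bis(methoxymethoxy)-3-(3-methylbut-2-en-1-yl)phenyl]-2-(3-methylbut-2-en-1-yl)prop-2-en-1-one, via aryne 20 (not isolated)
Conditions: CsF (4 equiv), THF, 125 °C, sealed tube
Reagents that add atoms: none
Why: Fluoride attacks silicon in 8 and triflate leaves, releasing aryne 20 slowly; the carboxylate of 19 adds to the aryne carbon remote from the C5 methoxymethoxy group (the future C8a), because that alkoxy group withdraws inductively and distorts the triple bond so that negative charge builds up on the carbon next to it (the future C4a). The aryl anion then sits ortho to the new aryl ester and attacks its carbonyl (4-exo-trig) to give a four-membered alkoxide that opens to the chelated o-acyl phenoxide, so O1–C8a and C4–C4a are formed in one operation and no ring stays closed. The closest known reaction type is the insertion of arynes into the C–O bond of carboxylic acids to give o-hydroxyaryl ketones, which is documented for α,β-unsaturated acids. No stereocentre is created and the E geometry of the acrylate is not touched. Three selectivities are needed: regioselectivity, secured by the alkoxy group beside the triple bond; acyl transfer rather than protonation of the aryl anion, favoured by the high temperature and the closeness of the ester carbonyl; and attack by the anionic carboxylate rather than an ene reaction of the aryne with the two prenyl groups, favoured by the low stationary aryne concentration that sparingly soluble CsF provides. Conjugate addition of the aryl anion to the β-carbon is disfavoured because that carbon is shielded by the ortho-substituted ring B and the alkene is trisubstituted. Any phenoxide that closes onward to 22 in the hot fluoride medium is not lost, since step 13 leads to the same compound.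

Step 13
Reactants: 21 (2E)-1-[2-hydroxy-4,6-bis(methoxymethoxy)phenyl]-3-[4-methoxy-2,5-bis(methoxymethoxy)-3-(3-methylbut-2-en-1-yl)phenyl]-2-(3-methylbut-2-en-1-yl)prop-2-en-1-one
Product: 22 racemic trans-(2R*,3S*)-5,7-bis(methoxymethoxy)-2-[4-methoxy-2,5-bis(methoxymethoxy)-3-(3-methylbut-2-en-1-yl)phenyl]-3-(3-methylbut-2-en-1-yl)chroman-4-one
Conditions: NaOAc, EtOH, reflux
Reagents that add atoms: none
Why: Intramolecular oxa-Michael addition (6-endo-trig) of the phenoxide to the enone; the 6′-alkoxy and α-prenyl groups twist the open chalcone out of conjugation, so the equilibrium should lie on the side of the flavanone. C2 and C3 are set under thermodynamic control (reversible closure and epimerisation at C3) as the trans racemate with both substituents equatorial; both centres are removed in step 14.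

Step 14
Reactants: 22 racemic trans-(2R*,3S*)-5,7-bis(methoxymethoxy)-2-[4-methoxy-2,5-bis(methoxymethoxy)-3-(3-methylbut-2-en-1-yl)phenyl]-3-(3-methylbut-2-en-1-yl)chroman-4-one
Product: 24 5,7-bis(methoxymethoxy)-2-[4-methoxy-2,5-bis(methoxymethoxy)-3-(3-methylbut-2-en-1-yl)phenyl]-3-(3-methylbut-2-en-1-yl)-4H-chromen-4-one, via silyl enol ether 23 (not isolated)
Conditions: TMSOTf, Et3N, CH2Cl2, 0 °C; filtration and evaporation; then DDQ, 2,6-lutidine, CH2Cl2, 0 °C → rt
Reagents that add atoms: none
Why: Soft enolisation gives the tetrasubstituted silyl enol ether without a free enolate that could open ring C; DDQ then abstracts hydride from C2, which is allylic to the enol ether, benzylic and next to O1, giving a silyloxybenzopyrylium ion that loses the silyl group to form the flavone (dehydrogenation of a silyl enol ether by a quinone). The mild temperature should spare the benzylic CH2 of the ring B prenyl group.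

Step 15
Reactants: 24 5,7-bis(methoxymethoxy)-2-[4-methoxy-2,5-bis(methoxymethoxy)-3-(3-methylbut-2-en-1-yl)phenyl]-3-(3-methylbut-2-en-1-yl)-4H-chromen-4-one
Product: 25 heteroartonin A
Conditions: 3 M HCl, MeOH, rt → 40 °C
Reagents that add atoms: none
Why: Acid-catalysed cleavage of the four aryl methoxymethyl acetals by transacetalisation to methanol; the reaction is stopped as soon as the last acetal is gone to keep the 2′-hydroxyl from adding to the neighbouring prenyl alkene.

## Compound list

1 | phloroglucinol (benzene-1,3,5-triol) | Oc1cc(O)cc(O)c1 | starting material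
2 | 3,5-bis(methoxymethoxy)phenol | COCOc1cc(O)cc(OCOC)c1 | intermediate
3 | 3,5-bis(methoxymethoxy)phenyl N-isopropylcarbamate | COCOc1cc(OCOC)cc(OC(=O)NC(C)C)c1 | intermediate
4 | 3,5-bis(methoxymethoxy)phenyl N-(tert-butyldimethylsilyl)-N-isopropylcarbamate (not isolated) | COCOc1cc(OCOC)cc(OC(=O)N(C(C)C)[Si](C)(C)C(C)(C)C)c1 | intermediate
5 | 3,5-bis(methoxymethoxy)-2-(trimethylsilyl)phenyl N-(tert-butyldimethylsilyl)-N-isopropylcarbamate (not isolated) | COCOc1cc(OCOC)c([Si](C)(C)C)c(OC(=O)N(C(C)C)[Si](C)(C)C(C)(C)C)c1 | intermediate
6 | 3,5-bis(methoxymethoxy)-2-(trimethylsilyl)phenyl N-isopropylcarbamate | COCOc1cc(OCOC)c([Si](C)(C)C)c(OC(=O)NC(C)C)c1 | intermediate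
7 | 3,5-bis(methoxymethoxy)-2-(trimethylsilyl)phenol (not isolated) | COCOc1cc(O)c([Si](C)(C)C)c(OCOC)c1 | intermediate
8 | 3,5-bis(methoxymethoxy)-2-(trimethylsilyl)phenyl trifluoromethanesulfonate | C[Si](C)(C)c1c(OCOC)cc(OCOC)cc1OS(=O)(=O)C(F)(F)F | intermediate
9 | methoxyhydroquinone (2-methoxybenzene-1,4-diol) | COc1cc(O)ccc1O | starting material
10 | 2-methoxy-1,4-bis(methoxymethoxy)benzene | COCOc1ccc(OCOC)c(OC)c1 | intermediate
11 | 1-bromo-4-methoxy-2,5-bis(methoxymethoxy)benzene | COCOc1cc(OC)c(OCOC)cc1Br | intermediate
12 | 4-methoxy-2,5-bis(methoxymethoxy)benzaldehyde | COCOc1cc(OC)c(OCOC)cc1C=O | intermediate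
13 | prenyl bromide (1-bromo-3-methylbut-2-ene) | CC(C)=CCBr | starting material
14 | lithium [4-methoxy-2,5-bis(methoxymethoxy)phenyl](4-methylpiperazin-1-yl)methanolate, racemic (not isolated) | [Li+].[O-]C(N1CCN(C)CC1)c1cc(OCOC)c(OC)cc1OCOC | intermediate
15 | 4-methoxy-2,5-bis(methoxymethoxy)-3-(3-methylbut-2-en-1-yl)benzaldehyde | O=Cc1cc(OCOC)c(OC)c(CC=C(C)C)c1OCOC | intermediate
16 | triethyl phosphonoacetate | CCOC(=O)CP(=O)(OCC)OCC | starting material
17 | ethyl 2-(diethoxyphosphoryl)-5-methylhex-4-enoate, racemic | CCOC(=O)C(CC=C(C)C)P(=O)(OCC)OCC | intermediate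
18 | ethyl (2E)-3-[4-methoxy-2,5-bis(methoxymethoxy)-3-(3-methylbut-2-en-1-yl)phenyl]-2-(3-methylbut-2-en-1-yl)prop-2-enoate | CCOC(=O)/C(CC=C(C)C)=C/c1cc(OCOC)c(OC)c(CC=C(C)C)c1OCOC | intermediate
19 | (2E)-3-[4-methoxy-2,5-bis(methoxymethoxy)-3-(3-methylbut-2-en-1-yl)phenyl]-2-(3-methylbut-2-en-1-yl)prop-2-enoic acid | OC(=O)/C(CC=C(C)C)=C/c1cc(OCOC)c(OC)c(CC=C(C)C)c1OCOC | intermediate
20 | 3,5-bis(methoxymethoxy)benzyne (1,2-didehydro-3,5-bis(methoxymethoxy)benzene; not isolated) | COCOC1=CC(OCOC)=CC#C1 | intermediate
21 | (2E)-1-[2-hydroxy-4,6-bis(methoxymethoxy)phenyl]-3-[4-methoxy-2,5-bis(methoxymethoxy)-3-(3-methylbut-2-en-1-yl)phenyl]-2-(3-methylbut-2-en-1-yl)prop-2-en-1-one | COCOc1cc(O)c(C(=O)/C(CC=C(C)C)=C/c2cc(OCOC)c(OC)c(CC=C(C)C)c2OCOC)c(OCOC)c1 | intermediate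
22 | racemic trans-(2R*,3S*)-5,7-bis(methoxymethoxy)-2-[4-methoxy-2,5-bis(methoxymethoxy)-3-(3-methylbut-2-en-1-yl)phenyl]-3-(3-methylbut-2-en-1-yl)chroman-4-one (one enantiomer drawn) | O=C1c2c(OCOC)cc(OCOC)cc2O[C@@H](c2cc(OCOC)c(OC)c(CC=C(C)C)c2OCOC)[C@@H]1CC=C(C)C | intermediate
23 | racemic 5,7-bis(methoxymethoxy)-2-[4-methoxy-2,5-bis(methoxymethoxy)-3-(3-methylbut-2-en-1-yl)phenyl]-3-(3-methylbut-2-en-1-yl)-4-(trimethylsilyloxy)-2H-chromene (not isolated) | C[Si](C)(C)OC1=C(CC=C(C)C)C(c2cc(OCOC)c(OC)c(CC=C(C)C)c2OCOC)Oc2cc(OCOC)cc(OCOC)c12 | intermediate
24 | 5,7-bis(methoxymethoxy)-2-[4-methoxy-2,5-bis(methoxymethoxy)-3-(3-methylbut-2-en-1-yl)phenyl]-3-(3-methylbut-2-en-1-yl)-4H-chromen-4-one | COc1c(OCOC)cc(-c2oc3cc(OCOC)cc(OCOC)c3c(=O)c2CC=C(C)C)c(OCOC)c1CC=C(C)C | intermediate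
25 | heteroartonin A, 5,7-dihydroxy-2-[2,5-dihydroxy-4-methoxy-3-(3-methylbut-2-en-1-yl)phenyl]-3-(3-methylbut-2-en-1-yl)-4H-chromen-4-one | COc1c(O)cc(-c2oc3cc(O)cc(O)c3c(=O)c2CC=C(C)C)c(O)c1CC=C(C)C | target

## Step count and least certain steps

Total step count: 15 (steps 1–4 for the silyl triflate, steps 5–8 for the aldehyde, step 9 for the phosphonate, steps 10–11 for the acid, step 12 for the union, steps 13–15 for the endgame).

Longest linear sequence: 10 steps (5, 6, 7, 8, 10, 11, 12, 13, 14, 15).

**Step 12 (key step).**
- What may go wrong: the aryl anion, stabilised by the neighbouring alkoxy group, is protonated by the carboxylic acid before it transfers the acyl group, which leads to plain O-arylation of the carboxylate. Further risks are an ene reaction of the aryne with a prenyl group and a second arylation of the product phenoxide.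
- Fallback: it sets out from 19 and returns at 21. The acid is coupled with N,O-dimethylhydroxylamine (EDC, i-Pr2NEt) to the N-methoxy-N-methylamide F1. 1,3,5-Tris(methoxymethoxy)benzene F2, made from 1 with an excess of the chloromethyl ether, is lithiated between two acetal oxygens with n-BuLi and added to F1 to give the 2′,4′,6′-tris(methoxymethoxy) chalcone F3. One equivalent of MgBr2·OEt2, chelated between the carbonyl and an ortho acetal oxygen, removes one of the two equivalent ortho methoxymethyl groups and gives 21.

**Step 8.**
- What may go wrong: loss of site selectivity in the lithiation. C6′ is also ortho to an acetal oxygen and could be metalated with help from the neighbouring alkoxide. Allylic transposition during the copper-mediated substitution is a lesser risk.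
- Fallback: it sets out from 12 and returns at 15, with the regiochemistry fixed by a sigmatropic shift instead of a lithiation. MgBr2·OEt2 removes the acetal ortho to the formyl group by chelation and gives 2-hydroxy-4-methoxy-5-(methoxymethoxy)benzaldehyde F4. Alkylation with 3-chloro-3-methylbut-1-yne (K2CO3, KI, CuI) gives the 2-methylbut-3-yn-2-yl ether F5. Semihydrogenation (H2, Pd/CaCO3 poisoned with Pb(OAc)2, quinoline) gives the 2-methylbut-3-en-2-yl ether F6. Aromatic Claisen rearrangement (N,N-diethylaniline, 130 °C) can only reach the free ortho position C3′ and gives 2-hydroxy-4-methoxy-5-(methoxymethoxy)-3-(3-methylbut-2-en-1-yl)benzaldehyde F7. Etherification with the chloromethyl ether then gives 15.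

**Step 3.**
- What may go wrong: lithiation between the two acetal oxygens (C4) instead of beside the carbamate, and partial cleavage of an aryl acetal by the silyl triflate during N-silylation.
- Fallback: it sets out from 2 and returns at 8, replacing directed metalation by halogenation and an anionic silyl shift. Amine-mediated ortho-bromination (NBS, cat. i-Pr2NH, CH2Cl2, −78 °C) gives 2-bromo-3,5-bis(methoxymethoxy)phenol F8. Hexamethyldisilazane gives its trimethylsilyl ether F9. n-BuLi at −78 °C triggers bromine–lithium exchange and 1,3-migration of silicon from oxygen to carbon (retro-Brook rearrangement), and the resulting lithium salt of 7 is trapped with Tf2O to give 8.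

**Step 14.**
- What may go wrong: reopening of ring C to the chalcone during silylation, and hydride abstraction by the quinone at the benzylic CH2 of the ring B prenyl group or at the CH2 of the C3 prenyl group instead of at C2.
- Fallback: it sets out from 22 and returns at 24 without any new intermediate. The ketone is dehydrogenated directly with IBX in DMSO at 45–75 °C. This acts through the iodine-bound enol of the ketone and needs neither a silyl enol ether nor a quinone.

**Step 15.**
- What may go wrong: acid-catalysed addition of the freed 2′-hydroxyl to the 3′-prenyl alkene (chroman formation), or hydration of a prenyl group, before the last acetal is cleaved.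
- Fallback: it sets out from 24 and returns at 25 without a Brønsted acid. TMSOTf and 2,2′-bipyridyl in MeCN at 0 °C convert the four aryl acetals, by way of N-(methoxymethyl)bipyridinium salts, into the tetrakis(trimethylsilyl) ether of heteroartonin A F10. This is hydrolysed with water in the same flask to 25.

## Further compounds

F1 | step 12 | (2E)-N-methoxy-N-methyl-3-[4-methoxy-2,5-bis(methoxymethoxy)-3-(3-methylbut-2-en-1-yl)phenyl]-2-(3-methylbut-2-en-1-yl)prop-2-enamide | CON(C)C(=O)/C(CC=C(C)C)=C/c1cc(OCOC)c(OC)c(CC=C(C)C)c1OCOC
F2 | step 12 | 1,3,5-tris(methoxymethoxy)benzene | COCOc1cc(OCOC)cc(OCOC)c1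
F3 | step 12 | (2E)-3-[4-methoxy-2,5-bis(methoxymethoxy)-3-(3-methylbut-2-en-1-yl)phenyl]-2-(3-methylbut-2-en-1-yl)-1-[2,4,6-tris(methoxymethoxy)phenyl]prop-2-en-1-one | COCOc1cc(OCOC)c(C(=O)/C(CC=C(C)C)=C/c2cc(OCOC)c(OC)c(CC=C(C)C)c2OCOC)c(OCOC)c1
F4 | step 8 | 2-hydroxy-4-methoxy-5-(methoxymethoxy)benzaldehyde | O=Cc1cc(OCOC)c(OC)cc1O
F5 | step 8 | 4-methoxy-5-(methoxymethoxy)-2-[(2-methylbut-3-yn-2-yl)oxy]benzaldehyde | O=Cc1cc(OCOC)c(OC)cc1OC(C)(C)C#C
F6 | step 8 | 4-methoxy-5-(methoxymethoxy)-2-[(2-methylbut-3-en-2-yl)oxy]benzaldehyde | O=Cc1cc(OCOC)c(OC)cc1OC(C)(C)C=C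
F7 | step 8 | 2-hydroxy-4-methoxy-5-(methoxymethoxy)-3-(3-methylbut-2-en-1-yl)benzaldehyde | O=Cc1cc(OCOC)c(OC)c(CC=C(C)C)c1O
F8 | step 3 | 2-bromo-3,5-bis(methoxymethoxy)phenol | COCOc1cc(O)c(Br)c(OCOC)c1
F9 | step 3 | [2-bromo-3,5-bis(methoxymethoxy)phenoxy]trimethylsilane | COCOc1cc(O[Si](C)(C)C)c(Br)c(OCOC)c1
F0 | step 14 | none | none
F10 | step 15 | 2-[4-methoxy-3-(3-methylbut-2-en-1-yl)-2,5-bis(trimethylsilyloxy)phenyl]-3-(3-methylbut-2-en-1-yl)-5,7-bis(trimethylsilyloxy)-4H-chromen-4-one | COc1c(O[Si](C)(C)C)cc(-c2oc3cc(O[Si](C)(C)C)cc(O[Si](C)(C)C)c3c(=O)c2CC=C(C)C)c(O[Si](C)(C)C)c1CC=C(C)C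
A1 | alternative 1 | 2-(2-hydroxy-4-methoxy-3-prenylphenyl)-5,7-bis(methoxymethoxy)-3-prenylchromen-4-one | COc1ccc(-c2oc3cc(OCOC)cc(OCOC)c3c(=O)c2CC=C(C)C)c(O)c1CC=C(C)C
A2 | alternative 1 | (3E)-1-diazo-4-[5,7-bis(methoxymethoxy)-4-oxo-3-prenyl-4H-chromen-2-yl]but-3-en-2-one | [N-]=[N+]=CC(=O)/C=C/c1oc2cc(OCOC)cc(OCOC)c2c(=O)c1CC=C(C)C
A3 | alternative 1 | 1-methoxy-5-methylhex-4-en-1-yne | COC#CCC=C(C)C
A4 | alternative 2 | racemic trans-3-prenylflavanone tetrakis(methoxymethyl) ether, identical with 22 | O=C1c2c(OCOC)cc(OCOC)cc2O[C@@H](c2cc(OCOC)c(OC)c(CC=C(C)C)c2OCOC)[C@@H]1CC=C(C)C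
A5 | alternative 2 | racemic 2-{(2E)-1-[4-methoxy-2,5-bis(methoxymethoxy)-3-prenylphenyl]-5-methylhexa-2,4-dien-1-yl}oxy-4,6-bis(methoxymethoxy)benzaldehyde | O=Cc1c(OCOC)cc(OCOC)cc1OC(/C=C/C=C(C)C)c1cc(OCOC)c(OC)c(CC=C(C)C)c1OCOC
A6 | alternative 3 | 2′-O-tert-butyldimethylsilyl-5,7-bis(methoxymethyl) ether of heteroartonin A | COc1c(O)cc(-c2oc3cc(OCOC)cc(OCOC)c3c(=O)c2CC=C(C)C)c(O[Si](C)(C)C(C)(C)C)c1CC=C(C)C
A7 | alternative 3 | 2-(tert-butyldimethylsilyloxy)-4-methoxy-3-prenylfuran | COc1coc(O[Si](C)(C)C(C)(C)C)c1CC=C(C)C
A8 | alternative 3 | 2-ethynyl-5,7-bis(methoxymethoxy)-3-prenyl-4H-chromen-4-one | C#Cc1oc2cc(OCOC)cc(OCOC)c2c(=O)c1CC=C(C)C
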